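**Plan** (benzofuranone numbering of the target: O1, C2 lactone carbonyl, C3 with the methylene, C3a, C4 ester carbon, C5 with the side chain, C6 with the methyl, C7, C7a)

- Retrosynthesis: the C3 methylene and the C4 ester are removed first. The lactone bond C7a–O1 is traced back to a temporary C2–C6 bond, which turns the target ring into a bicyclo[2.2.2]octan-2-one. That bicycle is cut at C5–C6 and C4–C3a.
- Feature used: C6 and C3a are 1,4-related ring carbons and C3a carries the arm C3–C2. Once C2 is tied to C6, the atoms C2, C3, C3a, C7a, C7, C6 form a cyclohex-2-enone in which C6 is the nucleophilic α′-carbon and C3a the electrophilic β-carbon. This matches the polarity of the two-carbon unit C5–C4 delivered as a nitroalkene.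
- Forward: enone 5 (four steps) and nitroalkene 10 (three steps) are joined in one double Michael addition that closes the carbocycle. The temporary ring is opened by Baeyer–Villiger oxidation, Nef reaction with β-elimination (creating C5=C6) and relactonization to the cis-fused lactone. C4 carbinol, ester, methylene and desilylation follow.
- Stereochemistry: C7a from a Corey–Bakshi–Shibata reduction. C3a from C7a in the key step (both bonds form anti to the silyloxy group). The side-chain centre, together with C4 and C5, from (S)-β-citronellene (chiral pool). C4 from a convex-face Luche reduction followed by Mitsunobu inversion with the acid of the ester.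

Key step: step 8

Remark: 1 and 6 are taken to be commercially available. Centres described as "not defined" become trigonal later, so their configuration has no consequence.

**Step 1**
Reactants: 1 1,4-dioxaspiro[4.5]dec-6-en-8-one
Product: 2 (8R)-1,4-dioxaspiro[4.5]dec-6-en-8-ol
Conditions: (S)-2-methyl-CBS-oxazaborolidine (10 mol %), catecholborane, toluene, −78 °C; MeOH, aq. NaOH
Reagents that add atoms: none
Why: Corey–Bakshi–Shibata reduction: hydride is delivered 1,2 to the carbonyl face that keeps the alkenyl arm (large group) away from the catalyst, so the (S)-catalyst should give the (R)-allylic alcohol, the carbon that later becomes C7a.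

**Step 2**
Reactants: 2 (8R)-1,4-dioxaspiro[4.5]dec-6-en-8-ol
Product: 3 tert-butyl-[(8R)-1,4-dioxaspiro[4.5]dec-6-en-8-yl]oxy-dimethylsilane
Conditions: tert-butyl(chloro)dimethylsilane, imidazole, DMF, rt
Reagents that add atoms: tert-butyl(chloro)dimethylsilane CC(C)(C)[Si](C)(C)Cl
Why: Standard imidazole-assisted silylation of a secondary allylic alcohol; no stereocentre is affected.

**Step 3**
Reactants: 3 tert-butyl-[(8R)-1,4-dioxaspiro[4.5]dec-6-en-8-yl]oxy-dimethylsilane
Product: 4 (4R)-4-[tert-butyl(dimethyl)silyl]oxycyclohex-2-en-1-one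
Conditions: pyridinium p-toluenesulfonate (0.2 equiv), acetone/H2O 9:1, 50 °C
Reagents that add atoms: water O
Why: Acid-catalysed ketal hydrolysis frees the enone carbonyl while the silyl ether is stable to this weak acid; the stereocentre is untouched.

**Step 4**
Reactants: 4 (4R)-4-[tert-butyl(dimethyl)silyl]oxycyclohex-2-en-1-one
Product: 5 (4R)-4-[tert-butyl(dimethyl)silyl]oxy-6-methylcyclohex-2-en-1-one (C6 not defined)
Conditions: LiN(iPr)2, THF, −78 °C; MeI, −78 to −30 °C
Reagents that add atoms: iodomethane CI
Why: Kinetic deprotonation of a cyclohex-2-enone occurs at the α′-methylene and the cross-conjugated lithium dienolate is C-methylated (enolate alkylation); the new centre is planarized again in step 8, so its configuration is irrelevant.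

**Step 5**
Reactants: 6 (3S)-3,7-dimethylocta-1,6-diene
Product: 8 (4S)-4-methylhex-5-en-1-ol, via aldehyde 7 (not isolated)
Conditions: O3 (1.0 equiv, indicator end-point), CH2Cl2/MeOH 4:1, −78 °C; then NaBH4, −78 to 0 °C
Reagents that add atoms: ozone [O-][O+]=O
Why: Chemoselective ozonolysis with reductive work-up: ozone attacks the electron-rich trisubstituted alkene much faster than the vinyl group and NaBH4 reduces the cleavage products to the primary alcohol; the chiral-pool stereocentre is not touched.

**Step 6**
Reactants: 8 (4S)-4-methylhex-5-en-1-ol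
Product: 9 tert-butyl-[(4S)-4-methylhex-5-enyl]oxy-diphenylsilane
Conditions: tert-butyl(chloro)diphenylsilane, imidazole, DMF, rt
Reagents that add atoms: tert-butyl(chloro)diphenylsilane CC(C)(C)[Si](Cl)(c1ccccc1)c1ccccc1
Why: Standard silylation of a primary alcohol; this silyl ether is chosen because it should survive the acidic and basic steps up to the end.

**Step 7**
Reactants: 9 tert-butyl-[(4S)-4-methylhex-5-enyl]oxy-diphenylsilane
Product: 10 tert-butyl-[(4S,5E)-4-methyl-6-nitrohex-5-enyl]oxy-diphenylsilane
Conditions: AgNO2 (3 equiv), TEMPO (1 equiv), 4 Å molecular sieves, 1,2-dichloroethane, 70 °C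
Reagents that add atoms: silver nitrite (AgNO2) [Ag+].[O-]N=O
Why: Radical nitration of a terminal alkene: the NO2 radical adds to the terminal carbon and TEMPO removes the adjacent hydrogen, which should give the (E)-nitroalkene without touching the allylic stereocentre.

**Step 8**
Reactants: 5 (4R)-4-[tert-butyl(dimethyl)silyl]oxy-6-methylcyclohex-2-en-1-one; 10 tert-butyl-[(4S,5E)-4-methyl-6-nitrohex-5-enyl]oxy-diphenylsilane
Product: 12 (1S,4S,8R)-8-[tert-butyl(dimethyl)silyl]oxy-6-[(2S)-5-[tert-butyl(diphenyl)silyl]oxypentan-2-yl]-1-methyl-5-nitrobicyclo[2.2.2]octan-2-one (C5 and C6 not defined), via lithium nitronate 11 (not isolated)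
Conditions: LiN(iPr)2 (1.05 equiv), THF, −78 °C, 1 h; 10 in THF, −78 to 0 °C; AcOH, −78 °C
Reagents that add atoms: none
Why: The kinetic cross-conjugated lithium dienolate of 5 adds through its α′-carbon (later C6) to the β-carbon of nitroalkene 10 (later C5), and the lithium nitronate 11 so formed closes through its carbon (later C4) onto the enone β-carbon (later C3a) in an intramolecular Michael addition, so both ring bonds arise in one flask as a formal [4+2] cycloaddition. The closest known reaction type is the sequential double Michael addition (anionic Diels–Alder reaction) of cyclohexenone α′-enolates with nitroalkenes and acrylates to give bicyclo[2.2.2]octan-2-ones. The later carbocycle C3a–C4–C5–C6–C7–C7a closes in the 6-exo-trig mode and the temporary carbonyl-bridged ring closes at the same time in the 6-endo-trig mode. The configuration at C3a is controlled by the silyloxy-bearing C7a: both bonds must form on the dienolate face anti to the allylic silyloxy group, which places that group syn to the carbonyl bridge and so fixes the cis relation between the C7a oxygen and the C3a–C3 bond of the later lactone, while the bridgehead C6 and the two carbons from the nitroalkene are stereocentres only for a time. The step needs regioselectivity (α′-carbon to nitroalkene β-carbon, nitronate carbon to enone β-carbon), which the polarity of both partners secures, and it must stop before the ketone enolate displaces nitrite to close a cyclopropane, which the low temperature, the absence of a dipolar cosolvent and the acetic acid quench should secure.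

**Step 9**
Reactants: 12 bicyclic nitro ketone
Product: 13 (1S,5S,9R)-9-[tert-butyl(dimethyl)silyl]oxy-7-[(2S)-5-[tert-butyl(diphenyl)silyl]oxypentan-2-yl]-1-methyl-6-nitro-2-oxabicyclo[3.2.2]nonan-3-one (C6 and C7 not defined)
Conditions: 3-chloroperbenzoic acid, NaHCO3, CH2Cl2, 0 °C to rt
Reagents that add atoms: 3-chloroperbenzoic acid OOC(=O)c1cccc(Cl)c1
Why: Baeyer–Villiger oxidation: the more substituted tertiary bridgehead carbon migrates with retention, so oxygen is inserted between the carbonyl carbon (later C2) and C6 and the temporary carbon–carbon bond becomes a tertiary lactone C–O bond.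

**Step 10**
Reactants: 13 bridged nitro lactone
Product: 15 2-[(1R,6R)-6-[tert-butyl(dimethyl)silyl]oxy-3-[(2S)-5-[tert-butyl(diphenyl)silyl]oxypentan-2-yl]-4-methyl-2-oxocyclohex-3-en-1-yl]acetic acid, via keto lactone 14 (not isolated)
Conditions: DBU (1.1 equiv), THF, 0 °C; aq. TiCl3, NH4OAc, THF/H2O, rt; then DBU (0.2 equiv), CH2Cl2, 0 °C; aq. citric acid
Reagents that add atoms: water O
Why: Reductive Nef reaction (the nitronate is reduced by TiCl3 to the imine, which is hydrolysed to ketone 14) followed by E1cB elimination: the new C4 ketone acidifies the C5 hydrogen and the tertiary carboxylate on C6 is expelled, which opens the temporary lactone and creates the tetrasubstituted C5=C6 enone regiospecifically, while the bridgehead position of C3a protects it from enolization until the ring has opened.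

**Step 11**
Reactants: 15 enone acid
Product: 17 (3aR,7aR)-5-[(2S)-5-[tert-butyl(diphenyl)silyl]oxypentan-2-yl]-6-methyl-3,3a,7,7a-tetrahydro-1-benzofuran-2,4-dione, via hydroxy acid 16 (not isolated)
Conditions: 48% aq. HF, MeCN, 0 °C to rt
Reagents that add atoms: none
Why: Aqueous HF cleaves the secondary tert-butyldimethylsilyl ether much faster than the primary tert-butyldiphenylsilyl ether, and the freed C7a hydroxyl, held cis to the acetic acid arm by the geometry fixed in step 8, should close the γ-lactone by acid-catalysed lactonization.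

**Step 12**
Reactants: 17 cis-fused enone lactone
Product: 18 (3aS,4R,7aR)-5-[(2S)-5-[tert-butyl(diphenyl)silyl]oxypentan-2-yl]-4-hydroxy-6-methyl-3a,4,7,7a-tetrahydro-3H-1-benzofuran-2-one
Conditions: NaBH4, CeCl3·7H2O, MeOH, −78 °C
Reagents that add atoms: none
Why: Luche reduction: the cerium-activated enone carbonyl is reduced 1,2 and hydride should attack from the convex face of the cis-fused bicycle (the face of the ring-fusion hydrogens), which places the new hydroxyl cis to the lactone ring, opposite to the target configuration at C4.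

**Step 13**
Reactants: 18 allylic alcohol with hydroxyl cis to the lactone ring
Product: 19 [(3aR,4S,7aR)-5-[(2S)-5-[tert-butyl(diphenyl)silyl]oxypentan-2-yl]-6-methyl-2-oxo-3a,4,7,7a-tetrahydro-3H-1-benzofuran-4-yl] 3-methylbutanoate
Conditions: 3-methylbutanoic acid, PPh3, diisopropyl azodicarboxylate, toluene, 0 °C to rt
Reagents that add atoms: 3-methylbutanoic acid CC(C)CC(=O)O
Why: Mitsunobu esterification: the alcohol is activated as an alkoxyphosphonium ion and displaced by the carboxylate in an SN2 reaction from the open convex face, so the ester is installed with inversion and C4 obtains the target configuration; SN2′ attack is disfavoured because the distal alkene carbon is fully substituted.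

**Step 14**
Reactants: 19 3-methylbutanoate with saturated lactone
Product: 22 [(3aR,4S,7aR)-5-[(2S)-5-[tert-butyl(diphenyl)silyl]oxypentan-2-yl]-6-methyl-3-methylidene-2-oxo-3a,4,7,7a-tetrahydro-1-benzofuran-4-yl] 3-methylbutanoate, via Mannich base 20 (not isolated), via ammonium iodide 21 (not isolated)
Conditions: LiN(SiMe3)2 (1.1 equiv), THF, −78 °C; dimethyl(methylidene)ammonium iodide, −78 to 0 °C; then MeI, CH2Cl2, rt; then aq. NaHCO3, rt
Reagents that add atoms: dimethyl(methylidene)ammonium iodide C=[N+](C)C.[I-]
Why: α-Methylenation of a lactone by the Mannich route: the γ-lactone α-hydrogens are more acidic than those of the acyclic ester, so one equivalent of base should give the lactone enolate selectively, which is aminomethylated by Eschenmoser's salt, and N-methylation followed by E1cB loss of trimethylamine creates the exocyclic methylene (the transient C3 stereocentre disappears).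

**Step 15**
Reactants: 22 silyl-protected α-methylene lactone
Product: 23 [(3aR,4S,7aR)-5-[(2S)-5-hydroxypentan-2-yl]-6-methyl-3-methylidene-2-oxo-3a,4,7,7a-tetrahydro-1-benzofuran-4-yl] 3-methylbutanoate
Conditions: Bu4NF, AcOH (1:1), THF, 0 °C to rt
Reagents that add atoms: none
Why: Fluoride-mediated desilylation buffered with acetic acid should remove the primary silyl ether without conjugate addition to the α-methylene lactone or acyl migration, giving the target.

**Compound list**

1 | 1,4-dioxaspiro[4.5]dec-6-en-8-one | O=C1C=CC2(CC1)OCCO2 | starting material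
2 | (8R)-1,4-dioxaspiro[4.5]dec-6-en-8-ol | C1COC2(O1)C=C[C@H](O)CC2 | intermediate
3 | tert-butyl-[(8R)-1,4-dioxaspiro[4.5]dec-6-en-8-yl]oxy-dimethylsilane | C1COC2(O1)C=C[C@H](O[Si](C)(C)C(C)(C)C)CC2 | intermediate
4 | (4R)-4-[tert-butyl(dimethyl)silyl]oxycyclohex-2-en-1-one | O=C1C=C[C@H](O[Si](C)(C)C(C)(C)C)CC1 | intermediate
5 | (4R)-4-[tert-butyl(dimethyl)silyl]oxy-6-methylcyclohex-2-en-1-one (C6 not defined) | O=C1C=C[C@H](O[Si](C)(C)C(C)(C)C)CC1C | intermediate
6 | (3S)-3,7-dimethylocta-1,6-diene, (S)-β-citronellene | C=C[C@@H](C)CCC=C(C)C | starting material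
7 | (4S)-4-methylhex-5-enal | C=C[C@@H](C)CCC=O | intermediate
8 | (4S)-4-methylhex-5-en-1-ol | C=C[C@@H](C)CCCO | intermediate
9 | tert-butyl-[(4S)-4-methylhex-5-enyl]oxy-diphenylsilane | C=C[C@@H](C)CCCO[Si](c1ccccc1)(c1ccccc1)C(C)(C)C | intermediate
10 | tert-butyl-[(4S,5E)-4-methyl-6-nitrohex-5-enyl]oxy-diphenylsilane | [O-][N+](=O)/C=C/[C@@H](C)CCCO[Si](c1ccccc1)(c1ccccc1)C(C)(C)C | intermediate
11 | lithium nitronate of (4R)-4-[tert-butyl(dimethyl)silyl]oxy-6-[(3S)-6-[tert-butyl(diphenyl)silyl]oxy-3-methyl-1-nitrohexan-2-yl]-6-methylcyclohex-2-en-1-one (new ring bond anti to the silyloxy group) | O=C1C=C[C@H](O[Si](C)(C)C(C)(C)C)C[C@@]1(C)C([C@@H](C)CCCO[Si](c2ccccc2)(c2ccccc2)C(C)(C)C)C=[N+]([O-])[O-].[Li+] | intermediate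
12 | (1S,4S,8R)-8-[tert-butyl(dimethyl)silyl]oxy-6-[(2S)-5-[tert-butyl(diphenyl)silyl]oxypentan-2-yl]-1-methyl-5-nitrobicyclo[2.2.2]octan-2-one (silyloxy syn to the carbonyl bridge; C5 and C6 not defined) | O=C1C[C@@H]2[C@H](O[Si](C)(C)C(C)(C)C)C[C@@]1(C)C([C@@H](C)CCCO[Si](c3ccccc3)(c3ccccc3)C(C)(C)C)C2[N+](=O)[O-] | intermediate
13 | (1S,5S,9R)-9-[tert-butyl(dimethyl)silyl]oxy-7-[(2S)-5-[tert-butyl(diphenyl)silyl]oxypentan-2-yl]-1-methyl-6-nitro-2-oxabicyclo[3.2.2]nonan-3-one (C6 and C7 not defined) | O=C1C[C@@H]2[C@H](O[Si](C)(C)C(C)(C)C)C[C@](C)(O1)C([C@@H](C)CCCO[Si](c3ccccc3)(c3ccccc3)C(C)(C)C)C2[N+](=O)[O-] | intermediate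
14 | (1S,5R,9R)-9-[tert-butyl(dimethyl)silyl]oxy-7-[(2S)-5-[tert-butyl(diphenyl)silyl]oxypentan-2-yl]-1-methyl-2-oxabicyclo[3.2.2]nonane-3,6-dione (C7 not defined) | O=C1C[C@@H]2[C@H](O[Si](C)(C)C(C)(C)C)C[C@](C)(O1)C([C@@H](C)CCCO[Si](c3ccccc3)(c3ccccc3)C(C)(C)C)C2=O | intermediate
15 | 2-[(1R,6R)-6-[tert-butyl(dimethyl)silyl]oxy-3-[(2S)-5-[tert-butyl(diphenyl)silyl]oxypentan-2-yl]-4-methyl-2-oxocyclohex-3-en-1-yl]acetic acid | OC(=O)C[C@@H]1[C@H](O[Si](C)(C)C(C)(C)C)CC(C)=C([C@@H](C)CCCO[Si](c2ccccc2)(c2ccccc2)C(C)(C)C)C1=O | intermediate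
16 | 2-[(1R,6R)-3-[(2S)-5-[tert-butyl(diphenyl)silyl]oxypentan-2-yl]-6-hydroxy-4-methyl-2-oxocyclohex-3-en-1-yl]acetic acid | OC(=O)C[C@@H]1[C@H](O)CC(C)=C([C@@H](C)CCCO[Si](c2ccccc2)(c2ccccc2)C(C)(C)C)C1=O | intermediate
17 | (3aR,7aR)-5-[(2S)-5-[tert-butyl(diphenyl)silyl]oxypentan-2-yl]-6-methyl-3,3a,7,7a-tetrahydro-1-benzofuran-2,4-dione (cis-fused) | O=C1C[C@H]2C(=O)C([C@@H](C)CCCO[Si](c3ccccc3)(c3ccccc3)C(C)(C)C)=C(C)C[C@H]2O1 | intermediate
18 | (3aS,4R,7aR)-5-[(2S)-5-[tert-butyl(diphenyl)silyl]oxypentan-2-yl]-4-hydroxy-6-methyl-3a,4,7,7a-tetrahydro-3H-1-benzofuran-2-one (hydroxyl cis to the lactone ring) | O=C1C[C@H]2[C@@H](O)C([C@@H](C)CCCO[Si](c3ccccc3)(c3ccccc3)C(C)(C)C)=C(C)C[C@H]2O1 | intermediate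
19 | [(3aR,4S,7aR)-5-[(2S)-5-[tert-butyl(diphenyl)silyl]oxypentan-2-yl]-6-methyl-2-oxo-3a,4,7,7a-tetrahydro-3H-1-benzofuran-4-yl] 3-methylbutanoate | O=C1C[C@H]2[C@H](OC(=O)CC(C)C)C([C@@H](C)CCCO[Si](c3ccccc3)(c3ccccc3)C(C)(C)C)=C(C)C[C@H]2O1 | intermediate
20 | 3-[(dimethylamino)methyl] derivative of 19 (C3 not defined) | CN(C)CC1C(=O)O[C@@H]2CC(C)=C([C@@H](C)CCCO[Si](c3ccccc3)(c3ccccc3)C(C)(C)C)[C@@H](OC(=O)CC(C)C)[C@H]12 | intermediate
21 | 3-[(trimethylammonio)methyl] iodide derived from 20 (C3 not defined) | C[N+](C)(C)CC1C(=O)O[C@@H]2CC(C)=C([C@@H](C)CCCO[Si](c3ccccc3)(c3ccccc3)C(C)(C)C)[C@@H](OC(=O)CC(C)C)[C@H]12.[I-] | intermediate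
22 | [(3aR,4S,7aR)-5-[(2S)-5-[tert-butyl(diphenyl)silyl]oxypentan-2-yl]-6-methyl-3-methylidene-2-oxo-3a,4,7,7a-tetrahydro-1-benzofuran-4-yl] 3-methylbutanoate | C=C1C(=O)O[C@@H]2CC(C)=C([C@@H](C)CCCO[Si](c3ccccc3)(c3ccccc3)C(C)(C)C)[C@@H](OC(=O)CC(C)C)[C@H]12 | intermediate
23 | [(3aR,4S,7aR)-5-[(2S)-5-hydroxypentan-2-yl]-6-methyl-3-methylidene-2-oxo-3a,4,7,7a-tetrahydro-1-benzofuran-4-yl] 3-methylbutanoate | C=C1C(=O)O[C@@H]2CC(C)=C([C@@H](C)CCCO)[C@@H](OC(=O)CC(C)C)[C@H]12 | target

**Step count and risks**

Total step count: 15 (steps 1–4 and steps 5–7 are two branches that meet in step 8). Longest linear sequence: 12 steps (steps 1–4 and 8–15).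

Steps most likely to fail, in order: step 8, step 13, step 10.

Step 8. The first carbon–carbon bond joins a fully substituted enolate carbon to a branched nitroalkene and may form slowly. The adduct may revert by retro-Michael reaction. The ketone enolate of the bicycle may also go on to displace nitrite and close a cyclopropane. In that case the same two bonds would be made by a thermal Diels–Alder reaction. Setting out from 5, LiN(iPr)2 and Me3SiCl (THF, −78 °C) would give the silyl dienol ether tert-butyl-dimethyl-[(1R)-5-methyl-4-trimethylsilyloxycyclohexa-2,4-dien-1-yl]oxysilane F1. Heating F1 with 10 (toluene, 120 °C, sealed tube) should give the bicyclo[2.2.2]oct-2-ene trimethylsilyl enol ether F2, again by addition anti to the silyloxy group. Mild hydrolysis (dilute aq. HCl, THF, 0 °C) comes back to 12.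

Step 13. Formation of the alkoxyphosphonium ion at the hindered concave-face hydroxyl may be slow, and elimination toward a diene or loss of stereochemical integrity through an allylic cation may compete with SN2 displacement. The fallback avoids inversion. Setting out from 17, a reagent-controlled reduction with (R)-2-methyl-CBS-oxazaborolidine (1 equiv) and catecholborane (toluene, −78 °C) should deliver hydride to the concave face and give the epimeric alcohol (3aS,4S,7aR)-5-[(2S)-5-[tert-butyl(diphenyl)silyl]oxypentan-2-yl]-4-hydroxy-6-methyl-3a,4,7,7a-tetrahydro-3H-1-benzofuran-2-one F3. Acylation of F3 with 3-methylbutanoic anhydride and 4-(dimethylamino)pyridine (CH2Cl2, rt), with retention, comes back to 19.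

Step 10. The hindered secondary nitro group may resist nitronate formation or be over-reduced, and prolonged base contact after ring opening may cause epimerization at C3a or loss of the silyloxy group. The fallback reaches the ketone through an isolable oxime. Setting out from 13, SnCl2·2H2O, PhSH and Et3N (MeCN, rt) should reduce the nitro group to the oxime of the bridged lactone F4. Exchange deoximation of F4 with glyoxylic acid (aq. AcOH, rt) comes back to 14, which is opened to 15 by the brief DBU treatment of step 10.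

**Further compounds**

F1 | step 8 | tert-butyl-dimethyl-[(1R)-5-methyl-4-trimethylsilyloxycyclohexa-2,4-dien-1-yl]oxysilane | C[Si](C)(C)OC1=C(C)C[C@@H](O[Si](C)(C)C(C)(C)C)C=C1
F2 | step 8 | trimethylsilyl enol ether of 12 (bicyclo[2.2.2]oct-2-ene cycloadduct, nitro- and side-chain-bearing carbons not defined) | C[Si](C)(C)OC1=C[C@@H]2[C@H](O[Si](C)(C)C(C)(C)C)C[C@@]1(C)C([C@@H](C)CCCO[Si](c3ccccc3)(c3ccccc3)C(C)(C)C)C2[N+](=O)[O-]
F3 | step 13 | (3aS,4S,7aR)-5-[(2S)-5-[tert-butyl(diphenyl)silyl]oxypentan-2-yl]-4-hydroxy-6-methyl-3a,4,7,7a-tetrahydro-3H-1-benzofuran-2-one (hydroxyl trans to the lactone ring) | O=C1C[C@H]2[C@H](O)C([C@@H](C)CCCO[Si](c3ccccc3)(c3ccccc3)C(C)(C)C)=C(C)C[C@H]2O1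
F4 | step 10 | 6-oxime of 14 (oxime geometry and C7 not defined) | O=C1C[C@@H]2[C@H](O[Si](C)(C)C(C)(C)C)C[C@](C)(O1)C([C@@H](C)CCCO[Si](c3ccccc3)(c3ccccc3)C(C)(C)C)C2=NO
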